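**Plan**
- Retrosynthesis: the two ester C–O bonds and the C8 ketone (from a silyl-protected 8α-alcohol) are cut first. Then the C3–C4 bond of ring A is cut: the cis-3,4-diol (secondary C3 carbinol next to the methyl-bearing tertiary C4 carbinol, beside the cis-fused C5/C10) is the retron of a ketone–aldehyde pinacol coupling between a C10 3-oxopropyl arm and a C5 acetyl arm held cis on ring B.
- Further cuts: C1=C2 (Wittig on a lactol), C7–isopropyl (epoxide opening), and C5–C6 plus C9–C10 (Diels–Alder of butadiene with an α-methylbutenolide made by ring-closing metathesis).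
- Forward: butenolide, then ring B by [4+2], then C7/C8 functionalisation, then two-carbon extension at C1, then ring A closed last by SmI2, then acylations and C8 oxidation.
- Stereochemistry: the carbinol centre of (R)-but-3-en-2-ol steers the cycloaddition (C5, C10). Carboxyl-delivered iodolactonisation and a trans-diaxial epoxide opening set C8 and C7. These two equatorial groups lock the chair through which the samarium chelate sets C3 and C4. The original carbinol centre is erased when it becomes the C4 ketone.

Key step: step 13

Remark: eudesmane numbering is used for every intermediate (C10 = quaternary carbon with the angular methyl and C1; C5 = CH carrying C4; ring B = C5–C10; β = face of the C10 methyl), and the butenolide is assumed to react on the face anti to its ring methyl, as 5-substituted 2(5H)-furanones generally do.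

Step 1
Reactants: 1 (R)-but-3-en-2-ol; 2 methacryloyl chloride
Product: 3 (R)-but-3-en-2-yl methacrylate
Conditions: Et3N, DMAP (cat.), CH2Cl2, 0 °C → rt
Reagents that add atoms: none
Why: DMAP-catalysed acylation of a secondary alcohol by an acid chloride (nucleophilic acyl substitution) does not touch the carbinol stereocentre.

Step 2
Reactants: 3 (R)-but-3-en-2-yl methacrylate
Product: 4 (R)-3,5-dimethylfuran-2(5H)-one
Conditions: second-generation Grubbs catalyst RuCl2(=CHPh)(H2IMes)(PCy3) (5 mol%), CH2Cl2, 40 °C
Reagents that add atoms: none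
Why: Ring-closing metathesis of an allyl methacrylate is a standard entry to α-methylbutenolides, driven by loss of ethene, with the carbinol centre untouched.

Step 3
Reactants: 4 (R)-3,5-dimethylfuran-2(5H)-one; 5 buta-1,3-diene
Product: 6 cis-fused lactone (3R)-3,7a-dimethyl-3a,4,7,7a-tetrahydro-2-benzofuran-1(3H)-one
Conditions: 5 (excess), BHT (cat.), toluene, 200 °C, sealed vessel
Reagents that add atoms: none
Why: Thermal Diels–Alder reaction of a 5-substituted 2(5H)-furanone: the diene adds suprafacially to the face anti to the ring methyl, so the cis fusion (C5–H and C10–CH3 both β) takes its absolute sense from the (R)-carbinol centre, and symmetric butadiene leaves no regiochemical question.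

Step 4
Reactants: 6 cis-fused lactone
Product: 8 bridged iodolactone 2-[(1R)-1-hydroxyethyl]-4-iodo-1-methyl-6-oxabicyclo[3.2.1]octan-7-one, via sodium hydroxy-carboxylate 7 (not isolated)
Conditions: NaOH, THF/H2O, 60 °C; then NaHCO3, I2, KI, 0 °C → rt, dark
Reagents that add atoms: sodium hydroxide, [Na+].[OH-]; iodine, II
Why: Saponification then iodolactonisation of a cyclohex-3-ene-1-carboxylate: the α-face carboxylate opens the β-iodonium ion at C8 in the usual five-membered mode, and anti addition fixes C8–O as α and C7–I as β.

Step 5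
Reactants: 8 bridged iodolactone
Product: 10 syn-epoxy lactone (7α,8α-epoxide of 6), via iodohydrin alkoxide 9 (not isolated)
Conditions: NaH, THF, 0 °C → rt
Reagents that add atoms: none
Why: Base-induced conversion of an iodolactone into the syn epoxide: the C4 alkoxide re-forms the less strained cis-fused γ-lactone by transacylation, and the freed C8 alkoxide displaces the anti-periplanar C7 iodide (intramolecular Williamson reaction, inversion at C7) to place the epoxide on the α face.

Step 6
Reactants: 10 syn-epoxy lactone; 11 isopropylmagnesium chloride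
Product: 12 fused lactone with 7β-isopropyl and 8α-hydroxyl groups
Conditions: 11 (2 equiv), CuI (10 mol%), THF, −40 → −20 °C; aq. NH4Cl
Reagents that add atoms: none
Why: Copper-catalysed Grignard opening of a cyclohexene oxide follows the Fürst–Plattner rule (trans-diaxial SN2 opening); only attack at C7 from the β face avoids a 1,3-diaxial clash between the incoming isopropyl group and the C10 methyl, so C7 becomes β-isopropyl and C8 keeps its α oxygen, while the lactone carbonyl next to the quaternary C10 should survive at low temperature.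

Step 7
Reactants: 12 hydroxy lactone
Product: 13 8α-(tert-butyldimethylsilyl) ether of 12
Conditions: TBSOTf, 2,6-lutidine, CH2Cl2, 0 °C
Reagents that add atoms: tert-butyldimethylsilyl triflate, CC(C)(C)[Si](C)(C)OS(=O)(=O)C(F)(F)F
Why: Silyl triflate with a hindered pyridine base is the standard silylation of a hindered secondary alcohol and creates no stereocentre.

Step 8
Reactants: 13 silyl ether lactone
Product: 14 lactol (C1 hemiacetal, both anomers)
Conditions: i-Bu2AlH (1.1 equiv), CH2Cl2, −78 °C; Rochelle salt
Reagents that add atoms: none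
Why: Partial reduction of a lactone by i-Bu2AlH stops at the lactol because the tetrahedral aluminium alkoxide is stable at −78 °C.

Step 9
Reactants: 14 lactol; 15 ethyl (triphenylphosphoranylidene)acetate
Product: 16 (E)-enoate with the C5 (R)-1-hydroxyethyl group free
Conditions: 15 (2.5 equiv), toluene, 90 °C
Reagents that add atoms: none
Why: Wittig olefination of a lactol through its open hydroxy-aldehyde form with a stabilised ylide gives the (E)-enoate under neutral conditions, which should keep the freed C4 hydroxyl from adding back to the hindered β-carbon.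

Step 10
Reactants: 16 (E)-enoate
Product: 17 saturated hydroxy ester
Conditions: H2 (1 atm), 10% Pd/C, EtOAc, rt
Reagents that add atoms: none
Why: Heterogeneous catalytic hydrogenation saturates the disubstituted conjugated alkene and leaves the silyl ether and ester alone.

Step 11
Reactants: 17 saturated hydroxy ester
Product: 18 1,6-diol (primary C3–OH, secondary C4–OH)
Conditions: LiAlH4, THF, 0 °C
Reagents that add atoms: none
Why: Hydride reduction of the ester to the primary alcohol is routine and the silyl ether tolerates it.

Step 12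
Reactants: 18 1,6-diol
Product: 19 keto-aldehyde (C10 3-oxopropyl arm and C5 acetyl arm cis on ring B)
Conditions: Dess–Martin periodinane (3 equiv), NaHCO3, CH2Cl2, 0 °C → rt; used at once
Reagents that add atoms: none
Why: Buffered Dess–Martin oxidation converts both hydroxyls without base, so the now enolisable C5 is not epimerised, and the carbinol centre that relayed the chirality is erased here.

Step 13
Reactants: 19 keto-aldehyde
Product: 20 8α-(tert-butyldimethylsilyloxy)-5βH-eudesmane-3α,4α-diol
Conditions: SmI2 (2.5 equiv), t-BuOH (2.5 equiv), THF, −78 → −20 °C, high dilution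
Reagents that add atoms: none
Why: Single-electron transfer from divalent samarium to the aldehyde, the more easily reduced carbonyl, gives the C3 ketyl, which adds to the samarium-bound C4 ketone; a second electron and protonation by t-BuOH give the diol. The closest known reaction type is the SmI2 intramolecular ketone–aldehyde pinacol coupling of 1,6-dicarbonyl compounds to cis-cyclohexane-1,2-diols. Ring A closes by 6-exo-trig attack of the ketyl carbon C3 on the C4 carbonyl. The two new carbinol centres are cis because both oxygens bridge one trivalent samarium; their sense relative to C5/C10 comes from a chair-like transition state built on the ring B chair that keeps the 7β-isopropyl and 8α-silyloxy groups equatorial, which makes the C5 acetyl axial and the C10 chain equatorial and so puts the C4 methyl equatorial, O-4 axial (α) and O-3 equatorial (α). The step needs ketyl formation at the aldehyde only and one of four diol diastereomers; the substrate secures this by having no other reducible group (C8 is a silyl ether) and by the trans-diequatorial C7/C8 lock, since the flipped chair would put both groups axial with the silyloxy group against the C10 chain.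

Step 14
Reactants: 20 diol; 21 angelic acid
Product: 23 3α-angelate with the 4α-hydroxyl free, via mixed Yamaguchi anhydride 22 (not isolated)
Conditions: 21, 2,4,6-trichlorobenzoyl chloride, Et3N, toluene, rt; then 20, 80 °C
Reagents that add atoms: none
Why: Yamaguchi esterification acylates the equatorial secondary hydroxyl and not the tertiary one, and a hindered mixed anhydride used without a nucleophilic catalyst is the usual way to keep the Z (angelate) geometry.

Step 15
Reactants: 23 3α-angelate
Product: 24 4α-acetate 3α-angelate 8α-silyl ether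
Conditions: Ac2O, DMAP, Et3N, CH2Cl2, 35 °C
Reagents that add atoms: acetic anhydride, CC(=O)OC(C)=O
Why: DMAP-catalysed (Steglich-type) acetylation is the standard method for tertiary alcohols, and the N-acetylpyridinium ion is small enough to reach the axial C4 hydroxyl.

Step 16
Reactants: 24 silyl ether
Product: 25 8α-alcohol
Conditions: HF·pyridine, pyridine, THF, 0 °C → rt
Reagents that add atoms: none
Why: Buffered fluoride desilylation cleaves the Si–O bond and leaves the angelate and the tertiary acetate.

Step 17
Reactants: 25 8α-alcohol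
Product: 26 target, 4α-acetoxy-3α-angeloyloxy-5βH,7αH-eudesman-8-one
Conditions: Dess–Martin periodinane, NaHCO3, CH2Cl2, rt
Reagents that add atoms: none
Why: Dess–Martin oxidation gives the C8 ketone under near-neutral conditions, and C7 stays β-isopropyl, which is also the favoured epimer because the 4β/10β methyls hold the cis-decalin in the conformer with this group equatorial.

**Compound list**
1 | (R)-but-3-en-2-ol | C[C@@H](O)C=C | starting material
2 | methacryloyl chloride | CC(=C)C(=O)Cl | starting material
3 | (R)-but-3-en-2-yl methacrylate | C[C@@H](OC(=O)C(C)=C)C=C | intermediate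
4 | (R)-3,5-dimethylfuran-2(5H)-one | C[C@H]1OC(=O)C(C)=C1 | intermediate
5 | buta-1,3-diene | C=CC=C | starting material
6 | (3R)-3,7a-dimethyl-3a,4,7,7a-tetrahydro-2-benzofuran-1(3H)-one, cis-fused, 3-CH3 cis to H-3a and 7a-CH3 (lactone C=O is C1 on C10, ring O on C4, alkene C7=C8) | C[C@H]1OC(=O)[C@]2(C)CC=CC[C@H]12 | intermediate
7 | sodium cis-2-[(1R)-1-hydroxyethyl]-1-methylcyclohex-4-ene-1-carboxylate | C[C@@H](O)[C@H]1CC=CC[C@@]1(C)C(=O)[O-].[Na+] | intermediate (not isolated)
8 | 2-[(1R)-1-hydroxyethyl]-4-iodo-1-methyl-6-oxabicyclo[3.2.1]octan-7-one (lactone O α on C8, iodine β on C7) | C[C@@H](O)[C@H]1C[C@H](I)[C@@H]2C[C@@]1(C)C(=O)O2 | intermediate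
9 | sodium alkoxide of the trans-iodohydrin of the fused lactone (8α-oxido, 7β-iodo) | C[C@H]1OC(=O)[C@]2(C)C[C@H]([O-])[C@@H](I)C[C@H]12.[Na+] | intermediate (not isolated)
10 | 7α,8α-epoxide of lactone 6 (epoxide syn to the lactone ring) | C[C@H]1OC(=O)[C@]2(C)C[C@@H]3O[C@@H]3C[C@H]12 | intermediate
11 | isopropylmagnesium chloride | CC(C)[Mg]Cl | starting material
12 | fused lactone of 6 with 7β-isopropyl and 8α-hydroxyl (trans) | C[C@H]1OC(=O)[C@]2(C)C[C@H](O)[C@@H](C(C)C)C[C@H]12 | intermediate
13 | 8α-O-TBS ether of 12 | C[C@H]1OC(=O)[C@]2(C)C[C@H](O[Si](C)(C)C(C)(C)C)[C@@H](C(C)C)C[C@H]12 | intermediate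
14 | lactol of 13 (C1 hemiacetal, anomer mixture) | C[C@H]1OC(O)[C@]2(C)C[C@H](O[Si](C)(C)C(C)(C)C)[C@@H](C(C)C)C[C@H]12 | intermediate
15 | ethyl (triphenylphosphoranylidene)acetate | CCOC(=O)C=P(c1ccccc1)(c1ccccc1)c1ccccc1 | starting material
16 | ethyl (E)-3-(ring B)prop-2-enoate; ring B carries 10β-CH3, the enoate arm α on C10, (R)-1-hydroxyethyl α on C5, 7β-isopropyl, 8α-OTBS | CCOC(=O)/C=C/[C@]1(C)C[C@H](O[Si](C)(C)C(C)(C)C)[C@@H](C(C)C)C[C@@H]1[C@@H](C)O | intermediate
17 | ethyl 3-(ring B)propanoate, otherwise as 16 | CCOC(=O)CC[C@]1(C)C[C@H](O[Si](C)(C)C(C)(C)C)[C@@H](C(C)C)C[C@@H]1[C@@H](C)O | intermediate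
18 | diol: 3-hydroxypropyl arm on C10, (R)-1-hydroxyethyl on C5, otherwise as 16 | OCCC[C@]1(C)C[C@H](O[Si](C)(C)C(C)(C)C)[C@@H](C(C)C)C[C@@H]1[C@@H](C)O | intermediate
19 | keto-aldehyde: 3-oxopropyl arm on C10 cis to acetyl on C5; 7β-isopropyl, 8α-OTBS | O=CCC[C@]1(C)C[C@H](O[Si](C)(C)C(C)(C)C)[C@@H](C(C)C)C[C@@H]1C(C)=O | intermediate
20 | 8α-(tert-butyldimethylsilyloxy)-5βH,7αH-eudesmane-3α,4α-diol | O[C@@H]1CC[C@]2(C)C[C@H](O[Si](C)(C)C(C)(C)C)[C@@H](C(C)C)C[C@@H]2[C@]1(C)O | intermediate
21 | angelic acid, (Z)-2-methylbut-2-enoic acid | C/C=C(/C)C(=O)O | starting material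
22 | angelic 2,4,6-trichlorobenzoic mixed anhydride | C/C=C(/C)C(=O)OC(=O)c1c(Cl)cc(Cl)cc1Cl | intermediate (not isolated)
23 | 3α-angeloyloxy-8α-(tert-butyldimethylsilyloxy)-5βH,7αH-eudesman-4α-ol | C/C=C(/C)C(=O)O[C@@H]1CC[C@]2(C)C[C@H](O[Si](C)(C)C(C)(C)C)[C@@H](C(C)C)C[C@@H]2[C@]1(C)O | intermediate
24 | 4α-acetoxy-3α-angeloyloxy-8α-(tert-butyldimethylsilyloxy)-5βH,7αH-eudesmane | C/C=C(/C)C(=O)O[C@@H]1CC[C@]2(C)C[C@H](O[Si](C)(C)C(C)(C)C)[C@@H](C(C)C)C[C@@H]2[C@]1(C)OC(C)=O | intermediate
25 | 4α-acetoxy-3α-angeloyloxy-5βH,7αH-eudesman-8α-ol | C/C=C(/C)C(=O)O[C@@H]1CC[C@]2(C)C[C@H](O)[C@@H](C(C)C)C[C@@H]2[C@]1(C)OC(C)=O | intermediate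
26 | 4α-acetoxy-3α-angeloyloxy-5βH,7αH-eudesman-8-one (CNP0322180.1) | C/C=C(/C)C(=O)O[C@@H]1CC[C@]2(C)CC(=O)[C@@H](C(C)C)C[C@@H]2[C@]1(C)OC(C)=O | target

Total steps: 17. Longest linear sequence: 17 steps (1 → 26).

**Steps most likely to fail**

Step 3. The trisubstituted, singly activated butenolide may react too slowly, so that diene polymerisation or thermal decay wins. The fallback sets out from 5 and changes the dienophile and the source of chirality. Citraconic anhydride adds butadiene in toluene at 110 °C to give racemic cis-1-methylcyclohex-4-ene-1,2-dicarboxylic anhydride F1. MeMgBr in THF at −78 °C opens the less hindered carbonyl (the one on the CH carbon). The keto acid is resolved by crystallising its salt with an enantiopure 1-phenylethylamine to give cis-2-acetyl-1-methylcyclohex-4-ene-1-carboxylic acid F2 with the ring configuration of 6. NaBH4 in aqueous NaOH should reduce the ketone anti to the quaternary centre (Felkin–Anh) to the sodium salt 7, and acidification closes this to 6, where the route is rejoined.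

Step 13. Facial discrimination at the ketone may be incomplete, or the aldehyde ketyl may be reduced further before it closes the ring. The fallback sets out from 19 and makes the ring as an alkene before adding the oxygens. Low-valent titanium (TiCl3(DME)1.5, Zn–Cu, DME, reflux, slow addition; McMurry coupling) should give 8α-(tert-butyldimethylsilyloxy)-5βH,7αH-eudesm-3-ene F3. mCPBA should attack the β face, away from the axial C9 bond, to give the 3β,4β-epoxide F4. Aqueous HClO4 in THF opens it trans-diaxially with water entering at the tertiary C4 from the α face, giving the 3β,4α-diol F5. Dess–Martin oxidation of the secondary hydroxyl gives the 4α-hydroxy-3-ketone F6. NaBH4 in MeOH at −20 °C delivers hydride axially from the β face to give the equatorial 3α-alcohol, which is 20.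

Step 15. The axial tertiary hydroxyl may resist acylation, and forcing conditions invite Z→E isomerisation of the neighbouring angelate. The fallback sets out from 20 and installs the acetate first through the diol. Trimethyl orthoacetate with PPTS in CH2Cl2 gives the cyclic 3α,4α-orthoacetate F7. Mild hydrolysis in aqueous acetic acid should deliver the acetyl group to the axial oxygen (stereoelectronic control in cyclic orthoester opening), giving the 4α-acetate 3α-alcohol F8. Yamaguchi esterification of F8 with angelic acid, as in step 14, then gives 24.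

**Further compounds**
F1 | step 3 | racemic cis-1-methylcyclohex-4-ene-1,2-dicarboxylic anhydride (enantiomer carried on is shown) | O=C1OC(=O)[C@]2(C)CC=CC[C@H]12
F2 | step 3 | cis-2-acetyl-1-methylcyclohex-4-ene-1-carboxylic acid (racemic, then resolved to the enantiomer shown) | CC(=O)[C@H]1CC=CC[C@@]1(C)C(=O)O
F3 | step 13 | 8α-(tert-butyldimethylsilyloxy)-5βH,7αH-eudesm-3-ene | CC1=CCC[C@]2(C)C[C@H](O[Si](C)(C)C(C)(C)C)[C@@H](C(C)C)C[C@H]12
F4 | step 13 | 3β,4β-epoxy-8α-(tert-butyldimethylsilyloxy)-5βH,7αH-eudesmane | C[C@]12O[C@H]1CC[C@]3(C)C[C@H](O[Si](C)(C)C(C)(C)C)[C@@H](C(C)C)C[C@H]23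
F5 | step 13 | 8α-(tert-butyldimethylsilyloxy)-5βH,7αH-eudesmane-3β,4α-diol | O[C@H]1CC[C@]2(C)C[C@H](O[Si](C)(C)C(C)(C)C)[C@@H](C(C)C)C[C@@H]2[C@]1(C)O
F6 | step 13 | 4α-hydroxy-8α-(tert-butyldimethylsilyloxy)-5βH,7αH-eudesman-3-one | O=C1CC[C@]2(C)C[C@H](O[Si](C)(C)C(C)(C)C)[C@@H](C(C)C)C[C@@H]2[C@]1(C)O
F7 | step 15 | cyclic methyl orthoacetate of diol 20 (3α,4α-O,O-(1-methoxyethylidene)) | COC1(C)O[C@@H]2CC[C@]3(C)C[C@H](O[Si](C)(C)C(C)(C)C)[C@@H](C(C)C)C[C@@H]3[C@]2(C)O1
F8 | step 15 | 4α-acetoxy-8α-(tert-butyldimethylsilyloxy)-5βH,7αH-eudesman-3α-ol | O[C@@H]1CC[C@]2(C)C[C@H](O[Si](C)(C)C(C)(C)C)[C@@H](C(C)C)C[C@@H]2[C@]1(C)OC(C)=O
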